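Assumption: poly-L-leucine is taken to give the (2R,3S)-epoxide of chalcone 4, as it does with parent chalcone; locants used below are O1, C2 (side chain), C3 (aryl), C4 (OH), C5 (CH2) for the oxolane and Cα for the side-chain carbinol carbon.

**Retrosynthetic overview**
- Target ⇐ epoxide-fused oxolane (3,6-dioxabicyclo[3.1.0]hexane): C3–H by invertive hydrogenolysis of the benzylic oxirane C–O bond, plus O-debenzylation.
- Bicycle ⇐ anti α-hydroxy-β-benzyloxy aryl ketone + vinylsulfonium C2 unit: O1–C5, C3–C4 and C4–O bonds in one operation; the oxolane closes first (ylide onto ketone), the oxirane second (betaine collapse).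
- Hydroxy ketone ⇐ trans-epoxy chalcone + BnOH (inversion at the benzylic carbon sets Cα).
- Epoxy ketone ⇐ chalcone ⇐ 4'-methoxyacetophenone + veratraldehyde; this first oxirane is consumed before the oxolane/oxirane pair is made.

**Route**

Step 1
Reactants: 1 4'-methoxyacetophenone; 2 3,4-dimethoxybenzaldehyde
Product: 4 (E)-3-(3,4-dimethoxyphenyl)-1-(4-methoxyphenyl)prop-2-en-1-one, via aldol adduct 3 (not isolated)
Conditions: NaOH (aq), EtOH, rt
Reagents that add atoms: none
Why: Claisen–Schmidt condensation, in which the acetophenone enolate adds to the non-enolisable aldehyde and aldol 3 dehydrates by E1cB to the conjugated (E)-enone; no stereocentre is formed.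

Step 2
Reactants: 4 (E)-chalcone
Product: 5 [(2R,3S)-3-(3,4-dimethoxyphenyl)oxiran-2-yl](4-methoxyphenyl)methanone
Conditions: poly-L-leucine (20 wt %), urea–H2O2 (1.2 equiv), DBU (1.5 equiv), THF, rt
Reagents that add atoms: urea–hydrogen peroxide, OO.NC(N)=O (one oxygen is transferred)
Why: Juliá–Colonna asymmetric nucleophilic epoxidation, in which the helical polypeptide controls the face of hydroperoxide addition to the enone and gives the trans-epoxy ketone in high ee (crystallisation upgrades it), fixing C2 (kept to the end) and the oxirane carbon that becomes Cα.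

Step 3
Reactants: 5 (2R,3S)-epoxy ketone
Product: 6 (2R,3R)-3-(benzyloxy)-3-(3,4-dimethoxyphenyl)-2-hydroxy-1-(4-methoxyphenyl)propan-1-one
Conditions: BnOH (10 equiv), BF3·OEt2 (10 mol %), CH2Cl2, −40 °C
Reagents that add atoms: benzyl alcohol, OCc1ccccc1
Why: Acid-catalysed regioselective epoxide alcoholysis, in which the activated oxirane opens at the benzylic carbon (charge stabilised by the dimethoxyphenyl ring, the carbon next to the carbonyl being deactivated) by backside attack of BnOH, inverting Cα from S to R and leaving C2 untouched, so the anti hydroxy ketone arrives with its two oxygens already differentiated.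

Step 4
Reactants: 6 anti α-hydroxy-β-benzyloxy ketone; 7 diphenyl(vinyl)sulfonium trifluoromethanesulfonate (1.3 equiv)
Product: 10 (1R,2R,5R)-2-[(R)-benzyloxy(3,4-dimethoxyphenyl)methyl]-1-(4-methoxyphenyl)-3,6-dioxabicyclo[3.1.0]hexane, via sulfonium ylide 8 (not isolated), via betaine 9 (not isolated)
Conditions: DBU (2 equiv), CH2Cl2, 0 °C → rt; filter through Et3N-deactivated silica
Reagents that add atoms: none
Why: Proposed new method: extension of the vinylsulfonium epoxy-annulation (closest known reaction type: the Aggarwal annulation of N-sulfonyl amino ketones with diphenylvinylsulfonium triflate) to an α-hydroxy aryl ketone, in which the alkoxide of 6 adds to the vinylsulfonium (oxa-Michael) to give ylide 8, the ylide carbon attacks the neighbouring aryl ketone in a five-membered intramolecular Corey–Chaykovsky addition to betaine 9, and the new alkoxide expels Ph2S to close the cis-fused oxirane, so oxolane and oxirane form in one operation; C3 and C4 are set by C2, because the tethered ylide attacks the carbonyl face that keeps the bulky C2 side chain beside the small carbonyl oxygen and away from the aryl group, placing the epoxide oxygen cis to the side chain.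

Step 5
Reactants: 10 epoxide-fused oxolane
Product: 12 (3S,4R,5S)-5-[(R)-(3,4-dimethoxyphenyl)(hydroxy)methyl]-4-(4-methoxyphenyl)oxolan-3-ol, via benzyl ether 11 (not isolated)
Conditions: H2 (1 atm), Pd/C (10 wt % Pd), EtOAc, rt
Reagents that add atoms: none
Why: Heterogeneous benzylic C–O hydrogenolysis, in which Pd cleaves the tertiary benzylic C3–O bond of the aryl oxirane with inversion (hydrogen enters anti to the leaving oxygen, from the open face opposite the C2 side chain), swinging the aryl group cis to both the C4–OH and the side chain to give the all-cis oxolane, while the same catalyst removes the benzyl ether (11 → 12) and the free secondary benzylic alcohol survives under neutral conditions.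

**Compound list**
1 | 4'-methoxyacetophenone | COc1ccc(cc1)C(C)=O | starting material
2 | 3,4-dimethoxybenzaldehyde (veratraldehyde) | COc1ccc(C=O)cc1OC | starting material
3 | 3-(3,4-dimethoxyphenyl)-3-hydroxy-1-(4-methoxyphenyl)propan-1-one, racemic aldol adduct | COc1ccc(cc1)C(=O)CC(O)c1ccc(OC)c(OC)c1 | intermediate (not isolated)
4 | (E)-3-(3,4-dimethoxyphenyl)-1-(4-methoxyphenyl)prop-2-en-1-one | COc1ccc(cc1)C(=O)/C=C/c1ccc(OC)c(OC)c1 | intermediate
5 | [(2R,3S)-3-(3,4-dimethoxyphenyl)oxiran-2-yl](4-methoxyphenyl)methanone, trans | COc1ccc(cc1)C(=O)[C@@H]1O[C@H]1c1ccc(OC)c(OC)c1 | intermediate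
6 | (2R,3R)-3-(benzyloxy)-3-(3,4-dimethoxyphenyl)-2-hydroxy-1-(4-methoxyphenyl)propan-1-one, anti | COc1ccc(cc1)C(=O)[C@H](O)[C@H](OCc1ccccc1)c1ccc(OC)c(OC)c1 | intermediate
7 | diphenyl(vinyl)sulfonium trifluoromethanesulfonate | C=C[S+](c1ccccc1)c1ccccc1.[O-]S(=O)(=O)C(F)(F)F | starting material
8 | sulfonium ylide: 6 as its 2-(diphenylsulfonio)ethyl ether at the C2 oxygen, carbanion on the carbon next to sulfur | COc1ccc(cc1)C(=O)[C@H](OC[CH-][S+](c1ccccc1)c1ccccc1)[C@H](OCc1ccccc1)c1ccc(OC)c(OC)c1 | intermediate (not isolated)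
9 | betaine: oxolane closed, C3 alkoxide cis to the C2 side chain, C4 diphenylsulfonio group trans to the alkoxide | COc1ccc(cc1)[C@@]1([O-])[C@@H]([S+](c2ccccc2)c2ccccc2)CO[C@@H]1[C@H](OCc1ccccc1)c1ccc(OC)c(OC)c1 | intermediate (not isolated)
10 | (1R,2R,5R)-2-[(R)-benzyloxy(3,4-dimethoxyphenyl)methyl]-1-(4-methoxyphenyl)-3,6-dioxabicyclo[3.1.0]hexane, epoxide oxygen cis to the side chain | COc1ccc(cc1)[C@@]12O[C@@H]1CO[C@@H]2[C@H](OCc1ccccc1)c1ccc(OC)c(OC)c1 | intermediate
11 | (3S,4R,5S)-5-[(R)-benzyloxy(3,4-dimethoxyphenyl)methyl]-4-(4-methoxyphenyl)oxolan-3-ol, all-cis | COc1ccc([C@H]2[C@@H]([C@H](OCc3ccccc3)c3ccc(OC)c(OC)c3)OC[C@H]2O)cc1 | intermediate (not isolated)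
12 | (3S,4R,5S)-5-[(R)-(3,4-dimethoxyphenyl)(hydroxy)methyl]-4-(4-methoxyphenyl)oxolan-3-ol, all-cis ring | COc1ccc([C@H]2[C@@H]([C@H](O)c3ccc(OC)c(OC)c3)OC[C@H]2O)cc1 | target

**Totals**
Total steps: 5. Longest linear sequence: 5 steps (from 1 or 2).

**Steps most likely to fail**

1. Step 4. The alkoxide is a weaker donor than a sulfonamide, the enolisable ketone can lose BnOH by E1cB or epimerise at C2, and the face selectivity is predicted, not proven. The fallback sets out from 6 and comes back at 10. The α-hydroxyl of 6 is allylated without strong base (allyl bromide, Ag2O, CH2Cl2) to the allyl ether F1. The aryl ketone is methylenated with Cp2TiMe2 (toluene, 65 °C) to the 1,1-disubstituted styrene diene F2. Ring-closing metathesis with second-generation Grubbs catalyst (CH2Cl2, 40 °C) gives the 3-aryl-2,5-dihydrofuran F3. NBS in aqueous THF forms the bromonium ion on the face away from the C2 side chain and water enters at benzylic C3, giving the bromohydrin F4. K2CO3 in MeOH then closes the oxirane on the face cis to the side chain, which is 10.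

2. Step 5. The hydrogenolysis may proceed with partial retention, the epoxide may isomerise on Pd to a ketone, or the Cα–O bond may be over-reduced. The fallback sets out from 10 and comes back at 12. Catalytic Bi(OTf)3 (CH2Cl2, 0 °C) triggers a Meinwald rearrangement (1,2-hydride shift to the anisyl-stabilised cation) to the oxolan-3-one F5 as a C3 epimer mixture. Soft enolisation (TBSOTf, Et3N, CH2Cl2) gives the aryl-conjugated silyl enol ether F6, in which C3 is planar again. Hydrogenation over Pd/C (H2, 5 bar, EtOAc) adds both hydrogens to the face away from the C2 side chain and removes the benzyl group, giving the all-cis silyl ether F7. TBAF in THF then gives 12.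

3. Step 3. The electron-rich benzylic centre can open with SN1 character (partial retention), and acyl migration can compete. The fallback sets out from 5 and comes back at 12; it gives up stereospecific substitution at Cα and fixes that centre last by chelation-controlled reduction. The mixture of 6 and its Cα epimer, the syn hydroxy ketone F8, is carried through steps 4 and 5 unchanged. F8 gives the epimeric bicyclic epoxide F9 and then the Cα-epimeric diol F10 beside 12. MnO2 (CH2Cl2, rt) oxidises only the benzylic carbinol of both epimers to the single aryl ketone F11. Zn(BH4)2 (Et2O, −20 °C) then delivers hydride to the zinc chelate between O1 and the carbonyl from the C2–H side, giving the erythro alcohol 12.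

**Further compounds**
F1 | step 4 | (2R,3R)-2-(allyloxy)-3-(benzyloxy)-3-(3,4-dimethoxyphenyl)-1-(4-methoxyphenyl)propan-1-one | COc1ccc(cc1)C(=O)[C@H](OCC=C)[C@H](OCc1ccccc1)c1ccc(OC)c(OC)c1
F2 | step 4 | diene: F1 with the ketone C=O replaced by C=CH2, configuration as in 6 | COc1ccc(cc1)C(=C)[C@H](OCC=C)[C@H](OCc1ccccc1)c1ccc(OC)c(OC)c1
F3 | step 4 | (S)-2-[(R)-benzyloxy(3,4-dimethoxyphenyl)methyl]-3-(4-methoxyphenyl)-2,5-dihydrofuran | COc1ccc(cc1)C1=CCO[C@@H]1[C@H](OCc1ccccc1)c1ccc(OC)c(OC)c1
F4 | step 4 | bromohydrin: 2-[(R)-benzyloxy(3,4-dimethoxyphenyl)methyl]-4-bromo-3-(4-methoxyphenyl)oxolan-3-ol, C3–OH cis to the side chain, C4–Br trans to the OH | COc1ccc(cc1)[C@@]1(O)[C@@H](Br)CO[C@@H]1[C@H](OCc1ccccc1)c1ccc(OC)c(OC)c1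
F5 | step 5 | (5S)-5-[(R)-benzyloxy(3,4-dimethoxyphenyl)methyl]-4-(4-methoxyphenyl)oxolan-3-one, epimer mixture at the aryl-bearing carbon | COc1ccc(cc1)C1C(=O)CO[C@@H]1[C@H](OCc1ccccc1)c1ccc(OC)c(OC)c1
F6 | step 5 | tert-butyldimethylsilyl enol ether of F5: (5S)-5-[(R)-benzyloxy(3,4-dimethoxyphenyl)methyl]-4-(4-methoxyphenyl)-3-(tert-butyldimethylsilyloxy)-2,5-dihydrofuran | COc1ccc(cc1)C1=C(O[Si](C)(C)C(C)(C)C)CO[C@@H]1[C@H](OCc1ccccc1)c1ccc(OC)c(OC)c1
F7 | step 5 | C4 O-tert-butyldimethylsilyl ether of 12, all-cis | COc1ccc([C@H]2[C@@H]([C@H](O)c3ccc(OC)c(OC)c3)OC[C@H]2O[Si](C)(C)C(C)(C)C)cc1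
F8 | step 3 | (2R,3S)-3-(benzyloxy)-3-(3,4-dimethoxyphenyl)-2-hydroxy-1-(4-methoxyphenyl)propan-1-one, syn | COc1ccc(cc1)C(=O)[C@H](O)[C@@H](OCc1ccccc1)c1ccc(OC)c(OC)c1
F9 | step 3 | (1R,2R,5R)-2-[(S)-benzyloxy(3,4-dimethoxyphenyl)methyl]-1-(4-methoxyphenyl)-3,6-dioxabicyclo[3.1.0]hexane | COc1ccc(cc1)[C@@]12O[C@@H]1CO[C@@H]2[C@@H](OCc1ccccc1)c1ccc(OC)c(OC)c1
F10 | step 3 | (3S,4R,5S)-5-[(S)-(3,4-dimethoxyphenyl)(hydroxy)methyl]-4-(4-methoxyphenyl)oxolan-3-ol, Cα epimer of 12 | COc1ccc([C@H]2[C@@H]([C@@H](O)c3ccc(OC)c(OC)c3)OC[C@H]2O)cc1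
F11 | step 3 | (3,4-dimethoxyphenyl)[(2S,3R,4S)-4-hydroxy-3-(4-methoxyphenyl)oxolan-2-yl]methanone | COc1ccc([C@H]2[C@@H](C(=O)c3ccc(OC)c(OC)c3)OC[C@H]2O)cc1
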